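## Retrosynthetic overview
1. The last disconnection is the butenolide C4–C5 bond. It joins the β-carbon of a crotonate to a formyl carbon, both acceptor carbons, so the crotonate is used as a (Z)-β-magnesiated enoate (β-acylvinyl anion).
2. In the same flask the lactone closes. A vinylogous E1cB opening of an oxirane then creates both exocyclic alkenes and releases the CH2OH group.
3. The γ,δ-epoxy enal comes from cross-metathesis of a 2-alkyl-2-vinyloxirane with crotonaldehyde. The oxirane comes from a chloromethyl ketone and vinylmagnesium bromide.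
4. The chloromethyl ketone comes from the C18 methyl ketone obtained by degrading and dehydrating (−)-sclareol, which supplies both stereocentres.
5. Ring order: decalin rings A and B are bought in, the sacrificial oxirane is made in step 4, and the butenolide is made last in step 7.

Assumption: the SMILES is read as (5Z) at the ylidene bond, (2E) at the side-chain alkene and (4aS,8aS) in the decalin (the sclareol series). Epimers at centres that later become sp2 are carried on unseparated.

Shorthand: Dr = (4aS,8aS)-2,5,5,8a-tetramethyl-3,4,4a,5,6,7,8,8a-octahydronaphthalen-1-yl.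

## Route

Step 1
Reactants: 1 (−)-sclareol [(13R)-labd-14-ene-8α,13-diol]
Product: 2 8α-hydroxy-14,15-dinorlabdan-13-one (4-[(1R,2R,4aS,8aS)-2-hydroxy-2,5,5,8a-tetramethyldecahydronaphthalen-1-yl]butan-2-one)
Conditions: KMnO4 (4 equiv), acetone–H2O, 0 °C → rt
Reagents that add atoms: none
Why: Permanganate oxidative cleavage of the tertiary vinyl carbinol (dihydroxylation, glycol cleavage, oxidative decarboxylation of the α-hydroxy acid) removes C-14 and C-15 and leaves the C-13 methyl ketone without touching the ring stereocentres.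

Step 2
Reactants: 2 8α-hydroxy-14,15-dinorlabdan-13-one
Product: 3 14,15-dinorlabd-8-en-13-one (4-Dr-butan-2-one)
Conditions: I2 (10 mol %), toluene, 85 °C
Reagents that add atoms: none
Why: E1 dehydration of the tertiary C-8 alcohol under equilibrating acid conditions (Zaitsev, thermodynamic control) funnels the alkene isomers to the tetrasubstituted Δ8(9) olefin, which erases C-8 and C-9 and keeps C-5 and C-10 as in the target.

Step 3
Reactants: 3 14,15-dinorlabd-8-en-13-one
Product: 5 1-chloro-4-Dr-butan-2-one, via lithium enolate 4 (not isolated)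
Conditions: LiN(iPr)2 (1.1 equiv), THF, −78 °C; TsCl (1.1 equiv), −78 → 0 °C
Reagents that add atoms: p-toluenesulfonyl chloride, Cc1ccc(cc1)S(=O)(=O)Cl; lithium diisopropylamide, [Li]N(C(C)C)C(C)C (lithium only in 4)
Why: Kinetic deprotonation at the methyl group followed by electrophilic α-chlorination of the enolate (chlorine transfer from the sulfonyl chloride) oxidises the carbon that becomes the CH2OH carbon and creates no stereocentre.

Step 4
Reactants: 5 1-chloro-4-Dr-butan-2-one; 6 vinylmagnesium bromide
Product: 8 2-ethenyl-2-(2-Dr-ethyl)oxirane (about 1:1 epimers at the oxirane carbon), via chlorohydrin 7 (not isolated)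
Conditions: 6 (1.2 equiv), THF, −78 °C; H2O; crude 7, K2CO3 (1.5 equiv), MeOH, rt
Reagents that add atoms: none
Why: Grignard 1,2-addition to the α-chloro ketone and halohydrin ring closure (intramolecular Williamson reaction) give the 2,2-disubstituted vinyl oxirane, whose unselectively formed quaternary centre is harmless because it becomes sp2 in step 7.

Step 5
Reactants: 8 2-ethenyl-2-(2-Dr-ethyl)oxirane; 9 (E)-crotonaldehyde
Product: 10 (2E)-3-[2-(2-Dr-ethyl)oxiran-2-yl]prop-2-enal
Conditions: 9 (5 equiv), second-generation Hoveyda–Grubbs catalyst (5 mol %), CH2Cl2, 40 °C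
Reagents that add atoms: none
Why: Olefin cross-metathesis of the terminal vinyl group with an enal partner gives the conjugated E-enal under thermodynamic control, while the tetrasubstituted ring alkene is inert to the ruthenium carbene.

Step 6
Reactants: 11 ethyl but-2-ynoate
Product: 12 ethyl (Z)-3-iodobut-2-enoate
Conditions: NaI (1.6 equiv), AcOH, 110 °C
Reagents that add atoms: sodium iodide, [Na+].[I-]
Why: Conjugate hydroiodination of the alkynoate proceeds by anti addition of iodide and a proton and places iodine cis to the ester, which is the geometry needed for later lactonisation.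

Step 7 (key step)
Reactants: 12 ethyl (Z)-3-iodobut-2-enoate; 10 (2E)-3-[2-(2-Dr-ethyl)oxiran-2-yl]prop-2-enal
Product: 15 (5Z)-5-[(2E)-3-(hydroxymethyl)-5-Dr-pent-2-en-1-ylidene]-4-methylfuran-2(5H)-one (CNP0288110.2), via magnesiated enoate 13 (not isolated), via epoxy butenolide 14 (not isolated)
Conditions: 12 (1.3 equiv), iPrMgCl (1.3 equiv), THF, −40 °C, 1 h; 10, −40 °C → rt; DBU (1.5 equiv), 0 °C → rt; H2O
Reagents that add atoms: isopropylmagnesium chloride, CC(C)[Mg]Cl (MgCl only in 13)
Why: Proposed new method: Knochel-type iodine–magnesium exchange turns the normally electrophilic β-carbon of the crotonate into a chelate-stabilised, configurationally stable β-acylvinyl anion (an sp2 homoenolate equivalent) that adds 1,2 to the equally electrophilic formyl carbon of 10, the (Z)-γ-alkoxide lactonises at once to 14, and DBU then removes the doubly activated H-5 so that the furanolate pushes through the E-alkene and opens the oxirane (vinylogous E1cB, 1,4-elimination) to free the CH2OH group, the 5Z geometry being enforced by A(1,3) strain with the 4-methyl group and the 2E geometry (expected major, roughly 5:1, minor isomer removed by chromatography) by opening through the s-trans-like conformer that keeps the oxirane CH2 anti to the alkene as in SN2′ openings of 2-methyl-2-vinyloxirane, while both sp3 centres of 14 vanish; the closest known reactions are the magnesiated-enoate/aldehyde butenolide synthesis, the DBU elimination of butenolide aldol adducts to γ-ylidenebutenolides and base-induced 1,4-eliminative openings of vinyl oxiranes.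

## Compound list
1 | (−)-sclareol | C[C@]12CCCC([C@@H]1CC[C@@]([C@@H]2CC[C@](C)(C=C)O)(C)O)(C)C | starting material
2 | 8α-hydroxy-14,15-dinorlabdan-13-one | C[C@]12CCCC([C@@H]1CC[C@@]([C@@H]2CCC(C)=O)(C)O)(C)C | intermediate
3 | 14,15-dinorlabd-8-en-13-one (4-Dr-butan-2-one) | CC(=O)CCC1=C(C)CC[C@H]2C(C)(C)CCC[C@]12C | intermediate
4 | lithium 4-Dr-but-1-en-2-olate (kinetic enolate) | [Li]OC(=C)CCC1=C(C)CC[C@H]2C(C)(C)CCC[C@]12C | intermediate
5 | 1-chloro-4-Dr-butan-2-one | ClCC(=O)CCC1=C(C)CC[C@H]2C(C)(C)CCC[C@]12C | intermediate
6 | vinylmagnesium bromide | C=C[Mg]Br | starting material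
7 | 3-(chloromethyl)-5-Dr-pent-1-en-3-ol (epimers at the carbinol carbon) | OC(CCl)(C=C)CCC1=C(C)CC[C@H]2C(C)(C)CCC[C@]12C | intermediate
8 | 2-ethenyl-2-(2-Dr-ethyl)oxirane (epimers at the oxirane carbon) | C=CC3(CO3)CCC1=C(C)CC[C@H]2C(C)(C)CCC[C@]12C | intermediate
9 | (E)-crotonaldehyde | C/C=C/C=O | starting material
10 | (2E)-3-[2-(2-Dr-ethyl)oxiran-2-yl]prop-2-enal (epimers at the oxirane carbon) | O=C/C=C/C3(CO3)CCC1=C(C)CC[C@H]2C(C)(C)CCC[C@]12C | intermediate
11 | ethyl but-2-ynoate | CC#CC(=O)OCC | starting material
12 | ethyl (Z)-3-iodobut-2-enoate | C/C(I)=C/C(=O)OCC | intermediate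
13 | ethyl (Z)-3-(chloromagnesio)but-2-enoate | C/C([Mg]Cl)=C/C(=O)OCC | intermediate
14 | 4-methyl-5-{(E)-2-[2-(2-Dr-ethyl)oxiran-2-yl]ethenyl}furan-2(5H)-one (diastereomer mixture at C-5 and the oxirane carbon) | CC1=CC(=O)OC1/C=C/C3(CO3)CCC4=C(C)CC[C@H]5C(C)(C)CCC[C@]45C | intermediate
15 | (5Z)-5-[(2E)-3-(hydroxymethyl)-5-Dr-pent-2-en-1-ylidene]-4-methylfuran-2(5H)-one | CC1=CC(=O)O/C1=C\C=C(\CO)CCC1=C(C)CC[C@H]2C(C)(C)CCC[C@]12C | target

## Step count and risks
Total step count: 7. Longest linear sequence: 6 (steps 1–5 and 7).

**Step 7 is the most likely to fail.**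
- Magnesium salts may open or rearrange the tertiary allylic oxirane before the aldehyde is consumed, and the oxirane opening may give a poorer E/Z ratio than expected.
- The fallback sets out from 8 and comes back at 15, by-passing 10 and 12.
- Commercial 5-hydroxy-4-methylfuran-2(5H)-one is condensed with benzenesulfinic acid (cat. camphorsulfonic acid, CH2Cl2) to give 4-methyl-5-(phenylsulfonyl)furan-2(5H)-one F1. Its C-5 is then a sulfone-stabilised carbanion centre, a masked acyl anion of the former formyl carbon.
- With Pd(PPh3)4 (zerovalent palladium, 5 mol %, THF, rt), 8 ionises to an alkoxy π-allyl complex. Its alkoxide deprotonates F1, and the carbanion attacks the unsubstituted allyl terminus to give 5-[(2E)-3-(hydroxymethyl)-5-Dr-pent-2-en-1-yl]-4-methyl-5-(phenylsulfonyl)furan-2(5H)-one F2.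
- DBU then expels benzenesulfinate and delivers 15.

**Step 5 is the second risk.**
- The quaternary allylic carbon slows metathesis, and the product is acid-sensitive.
- The fallback sets out from 5 and comes back at 10. It brings in the three-carbon unit as a preformed nucleophile instead of building it by metathesis.
- Commercial (E)-3-(tributylstannyl)prop-2-en-1-ol and n-BuLi (2.1 equiv, THF, −78 °C) give lithium (E)-3-lithioprop-2-en-1-olate F3.
- F3 adds to 5, and the lithium chlorohydrinate closes on warming to (2E)-3-[2-(2-Dr-ethyl)oxiran-2-yl]prop-2-en-1-ol F4.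
- Neutral oxidation with MnO2 (CH2Cl2, rt) gives 10.

**Step 3 is the third risk.**
- Proton exchange can cause over-chlorination or loss of regiocontrol.
- The fallback sets out from 3 (through enolate 4) and comes back at 8. The oxirane CH2 now comes from a sulfur ylide, and the old methyl group becomes part of the vinyl group.
- Enolate 4 is trapped with dimethylmethylideneammonium iodide to give 1-(dimethylamino)-5-Dr-pentan-3-one F5.
- Quaternisation with MeI and treatment with NaHCO3 give 5-Dr-pent-1-en-3-one F6.
- Dimethylsulfonium methylide (trimethylsulfonium iodide, NaH, DMSO–THF, 0 °C) adds 1,2 (Corey–Chaykovsky epoxidation) to give 8.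

## Further compounds
F1 | step 7 | 4-methyl-5-(phenylsulfonyl)furan-2(5H)-one | CC1=CC(=O)OC1S(=O)(=O)c2ccccc2
F2 | step 7 | 5-[(2E)-3-(hydroxymethyl)-5-Dr-pent-2-en-1-yl]-4-methyl-5-(phenylsulfonyl)furan-2(5H)-one (epimers at C-5) | CC1=CC(=O)OC1(C/C=C(/CO)CCC2=C(C)CC[C@H]3C(C)(C)CCC[C@]23C)S(=O)(=O)c4ccccc4
F3 | step 5 | lithium (E)-3-lithioprop-2-en-1-olate | [Li]/C=C/CO[Li]
F4 | step 5 | (2E)-3-[2-(2-Dr-ethyl)oxiran-2-yl]prop-2-en-1-ol (epimers at the oxirane carbon) | OC/C=C/C3(CO3)CCC1=C(C)CC[C@H]2C(C)(C)CCC[C@]12C
F5 | step 3 | 1-(dimethylamino)-5-Dr-pentan-3-one | CN(C)CCC(=O)CCC1=C(C)CC[C@H]2C(C)(C)CCC[C@]12C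
F6 | step 3 | 5-Dr-pent-1-en-3-one | C=CC(=O)CCC1=C(C)CC[C@H]2C(C)(C)CCC[C@]12C
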